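The oxane ring is read as a 2,4,6-trideoxyhexopyranose. Its C3–C4 and C5–C6 bonds, the C4 hydroxyl and the ring oxygen on C6 are what a 2-deoxyribose-5-phosphate aldolase (DERA) produces when it adds two acetaldehyde units in sequence to an aldehyde. The precursor is therefore an open-chain O-benzylated (S)-2-hydroxy-3-arylpropanal from the chiral pool (L-tyrosine-derived 4-hydroxyphenyllactate); one enzymatic operation forms both C–C bonds, sets C4 and C6 and delivers the lactol. The guaiacyl ring is then placed on the anomeric carbon C2 by axial attack of an arylzinc on the oxocarbenium ion (2,6-trans), and hydrogenolysis finishes the route.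

Key step: step 3

Remark: oxane numbering of the target is used throughout (O1; C2 carries the guaiacyl ring; C4 the ring hydroxyl; C6 the side chain; C7 is the side-chain carbinol). Compound 1 is taken as commercially available in enantiopure form. Lactol 7 and sulfones 8 and 9 are carried as anomer mixtures, because C2 is set only in step 6.

Step 1
Reactants: 1 methyl (2S)-2-hydroxy-3-(4-hydroxyphenyl)propanoate
Product: 2 methyl (2S)-2-(benzyloxy)-3-[4-(benzyloxy)phenyl]propanoate
Conditions: BnBr (3 equiv), Ag2O (2.5 equiv), CH2Cl2–DMF, rt, dark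
Reagents that add atoms: benzyl bromide, BrCc1ccccc1
Why: Silver oxide-mediated Williamson etherification benzylates the phenol and the α-hydroxy ester oxygen without a strong base, so the ester should not enolise and the S centre from the chiral pool should be kept.

Step 2
Reactants: 2 methyl (2S)-2-(benzyloxy)-3-[4-(benzyloxy)phenyl]propanoate
Product: 3 (2S)-2-(benzyloxy)-3-[4-(benzyloxy)phenyl]propanal
Conditions: i-Bu2AlH (1.1 equiv), CH2Cl2, −78 °C; MeOH, then aq. potassium sodium tartrate; used crude at once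
Reagents that add atoms: none
Why: Half-reduction of an α-alkoxy ester with i-Bu2AlH should stop at the chelated aluminium hemiacetal at −78 °C, which releases the aldehyde only on work-up, and immediate use limits α-epimerisation.

Step 3
Reactants: 3 (2S)-2-(benzyloxy)-3-[4-(benzyloxy)phenyl]propanal; 4 acetaldehyde (2 equiv incorporated)
Product: 7 (4R,6S)-6-{(1S)-1-(benzyloxy)-2-[4-(benzyloxy)phenyl]ethyl}oxane-2,4-diol (lactol), via mono-aldol β-hydroxy aldehyde 5 (not isolated), via open-chain 3,5-dihydroxy aldehyde 6 (not isolated)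
Conditions: 2-deoxy-D-ribose-5-phosphate aldolase (DERA, EC 4.1.2.4; acetaldehyde-tolerant variant, cell-free extract), acetaldehyde (2.5 equiv, slow feed), triethanolamine buffer pH 7.5, 20% v/v DMSO, 25 °C
Reagents that add atoms: none
Why: The active-site lysine of DERA, a Schiff-base (enamine) aldolase, converts acetaldehyde into an enamine that adds to the Si face of the carbonyl of 3 to form the C5–C6 bond and, after hydrolysis, β-hydroxy aldehyde 5; because O7 is benzylated, 5 cannot rest as a furanose hemiacetal, so it returns as acceptor for a second enamine, again on the Si face, which forms the C3–C4 bond and gives 6. The closest known reaction is the DERA-catalysed sequential double aldol addition of acetaldehyde to α-heteroatom-substituted acetaldehydes that is used to make statin lactols. The one ring closed is the oxane, by spontaneous 6-exo-trig hemiacetalisation of the C6 hydroxyl onto the C2 aldehyde, which removes 6 from the aldol equilibria and stops the chain after two additions. C6 (S) and C4 (R in the lactol; the same spatial arrangement is S in the target) are both set by the enzyme under catalyst control, which gives the 4,6-trans pattern, while C7 comes unchanged from 1. The step needs catalyst control to override the Felkin preference of the α-benzyloxy aldehyde, because the required C6/C7 relationship is syn and the acceptor has the configuration opposite to that of the natural D-configured substrate; the enzyme-fixed enamine geometry should secure the face, and an acetaldehyde-tolerant variant with DMSO as cosolvent is chosen to take the lipophilic acceptor.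

Step 4
Reactants: 7 (4R,6S)-6-{(1S)-1-(benzyloxy)-2-[4-(benzyloxy)phenyl]ethyl}oxane-2,4-diol
Product: 8 (4R,6S)-2-(benzenesulfonyl)-6-{(1S)-1-(benzyloxy)-2-[4-(benzyloxy)phenyl]ethyl}oxan-4-ol
Conditions: PhSO2H (2 equiv), CaCl2 (powdered, anhydrous), CH2Cl2, rt
Reagents that add atoms: benzenesulfinic acid, O=S(O)c1ccccc1
Why: Anomeric sulfone formation should proceed by acid-promoted ionisation of the lactol to the oxocarbenium ion and capture by sulfinate at sulfur, with CaCl2 binding the water, and the secondary C4 hydroxyl is not expected to take part.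

Step 5
Reactants: 8 (4R,6S)-2-(benzenesulfonyl)-6-{(1S)-1-(benzyloxy)-2-[4-(benzyloxy)phenyl]ethyl}oxan-4-ol
Product: 9 (4R,6S)-2-(benzenesulfonyl)-4-(benzyloxy)-6-{(1S)-1-(benzyloxy)-2-[4-(benzyloxy)phenyl]ethyl}oxane
Conditions: 2-benzyloxy-1-methylpyridinium triflate (2 equiv), MgO (2 equiv), PhCF3, 83 °C
Reagents that add atoms: 2-benzyloxy-1-methylpyridinium triflate, C[n+]1ccccc1OCc1ccccc1.[O-]S(=O)(=O)C(F)(F)F
Why: Neutral benzyl transfer from the 2-benzyloxypyridinium salt, buffered by MgO, should etherify the hindered C4 alcohol without base that could eliminate sulfinate or acid that could ionise the anomeric sulfone.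

Step 6
Reactants: 9 (4R,6S)-2-(benzenesulfonyl)-4-(benzyloxy)-6-{(1S)-1-(benzyloxy)-2-[4-(benzyloxy)phenyl]ethyl}oxane; 10 1-(benzyloxy)-4-bromo-2-methoxybenzene
Product: 13 (2S,4S,6S)-4-(benzyloxy)-2-[4-(benzyloxy)-3-methoxyphenyl]-6-{(1S)-1-(benzyloxy)-2-[4-(benzyloxy)phenyl]ethyl}oxane, via arylmagnesium bromide 11 (not isolated), via diarylzinc 12 (not isolated)
Conditions: 10, Mg, THF, rt; ZnBr2 (0.5 equiv per Mg), 0 °C; then 9, THF, rt
Reagents that add atoms: none
Why: In this anomeric sulfone–organozinc coupling the magnesium and zinc halides assist loss of sulfinate to give the oxocarbenium ion, whose favoured half-chair has the C6 side chain pseudo-equatorial and the C4 benzyloxy group pseudo-axial, so that axial, chair-like attack of the arylzinc should place the aryl group trans to C6 and cis to the C4 oxygen and set C2 as S.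

Step 7
Reactants: 13 (2S,4S,6S)-4-(benzyloxy)-2-[4-(benzyloxy)-3-methoxyphenyl]-6-{(1S)-1-(benzyloxy)-2-[4-(benzyloxy)phenyl]ethyl}oxane
Product: 14 (2S,4S,6S)-2-(4-hydroxy-3-methoxyphenyl)-6-[(1S)-1-hydroxy-2-(4-hydroxyphenyl)ethyl]oxan-4-ol
Conditions: H2 (1 atm), 10% Pd/C, EtOAc–MeOH, rt
Reagents that add atoms: none
Why: Catalytic hydrogenolysis should cleave the four O-benzyl groups while the ring C2–O1 bond, a C-aryl glycoside-type benzylic ether, reacts much more slowly, and the neutral medium avoids acid-mediated epimerisation of C2 to the more stable 2,6-cis isomer.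

Compound list
1 | methyl (2S)-2-hydroxy-3-(4-hydroxyphenyl)propanoate | COC(=O)[C@@H](O)Cc1ccc(O)cc1 | starting material
2 | methyl (2S)-2-(benzyloxy)-3-[4-(benzyloxy)phenyl]propanoate | COC(=O)[C@@H](OCc1ccccc1)Cc1ccc(OCc2ccccc2)cc1 | intermediate
3 | (2S)-2-(benzyloxy)-3-[4-(benzyloxy)phenyl]propanal | O=C[C@@H](OCc1ccccc1)Cc1ccc(OCc2ccccc2)cc1 | intermediate
4 | acetaldehyde | CC=O | starting material
5 | (3S,4S)-4-(benzyloxy)-5-[4-(benzyloxy)phenyl]-3-hydroxypentanal | O=CC[C@H](O)[C@@H](OCc1ccccc1)Cc1ccc(OCc2ccccc2)cc1 | intermediate (not isolated)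
6 | (3R,5S,6S)-6-(benzyloxy)-7-[4-(benzyloxy)phenyl]-3,5-dihydroxyheptanal | O=CC[C@H](O)C[C@H](O)[C@@H](OCc1ccccc1)Cc1ccc(OCc2ccccc2)cc1 | intermediate (not isolated)
7 | (4R,6S)-6-{(1S)-1-(benzyloxy)-2-[4-(benzyloxy)phenyl]ethyl}oxane-2,4-diol (anomer mixture) | OC1C[C@H](O)C[C@@H]([C@@H](OCc2ccccc2)Cc2ccc(OCc3ccccc3)cc2)O1 | intermediate
8 | (4R,6S)-2-(benzenesulfonyl)-6-{(1S)-1-(benzyloxy)-2-[4-(benzyloxy)phenyl]ethyl}oxan-4-ol (anomer mixture) | O=S(=O)(c1ccccc1)C1C[C@H](O)C[C@@H]([C@@H](OCc2ccccc2)Cc2ccc(OCc3ccccc3)cc2)O1 | intermediate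
9 | (4R,6S)-2-(benzenesulfonyl)-4-(benzyloxy)-6-{(1S)-1-(benzyloxy)-2-[4-(benzyloxy)phenyl]ethyl}oxane (anomer mixture) | O=S(=O)(c1ccccc1)C1C[C@H](OCc2ccccc2)C[C@@H]([C@@H](OCc2ccccc2)Cc2ccc(OCc3ccccc3)cc2)O1 | intermediate
10 | 1-(benzyloxy)-4-bromo-2-methoxybenzene | COc1cc(Br)ccc1OCc1ccccc1 | starting material
11 | [4-(benzyloxy)-3-methoxyphenyl]magnesium bromide | COc1cc([Mg]Br)ccc1OCc1ccccc1 | intermediate (not isolated)
12 | bis[4-(benzyloxy)-3-methoxyphenyl]zinc | COc1cc([Zn]c2ccc(OCc3ccccc3)c(OC)c2)ccc1OCc1ccccc1 | intermediate (not isolated)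
13 | (2S,4S,6S)-4-(benzyloxy)-2-[4-(benzyloxy)-3-methoxyphenyl]-6-{(1S)-1-(benzyloxy)-2-[4-(benzyloxy)phenyl]ethyl}oxane | COc1cc([C@@H]2C[C@H](OCc3ccccc3)C[C@@H]([C@@H](OCc3ccccc3)Cc3ccc(OCc4ccccc4)cc3)O2)ccc1OCc1ccccc1 | intermediate
14 | (2S,4S,6S)-2-(4-hydroxy-3-methoxyphenyl)-6-[(1S)-1-hydroxy-2-(4-hydroxyphenyl)ethyl]oxan-4-ol | COc1cc([C@@H]2C[C@H](O)C[C@@H]([C@@H](O)Cc3ccc(O)cc3)O2)ccc1O | target

Total step count: 7
Longest linear sequence: 7 steps (1 to 14)

Steps most likely to fail

Step 3 (enzymatic double aldol). The lipophilic, α-branched acceptor may turn over slowly. The sequence may stall after the first addition. The C6/C7 relationship may erode if 3 epimerises at its α-carbon and the enzyme then prefers the enantiomeric acceptor. The fallback sets out from 3 and comes back to the route at 7. A chelation-controlled vinylogous Mukaiyama aldol addition of 1-methoxy-1,3-bis(trimethylsilyloxy)buta-1,3-diene to 3 (TiCl4, CH2Cl2, −78 °C) should give the 5,6-syn adduct methyl (5S,6S)-6-(benzyloxy)-7-[4-(benzyloxy)phenyl]-5-hydroxy-3-oxoheptanoate F1. A Narasaka–Prasad reduction (Et2BOMe, NaBH4, THF–MeOH, −78 °C) should give the 3,5-syn diol methyl (3R,5S,6S)-6-(benzyloxy)-7-[4-(benzyloxy)phenyl]-3,5-dihydroxyheptanoate F2. Acid-catalysed lactonisation (cat. TsOH, toluene, rt) should give (4R,6S)-6-{(1S)-1-(benzyloxy)-2-[4-(benzyloxy)phenyl]ethyl}-4-hydroxyoxan-2-one F3, and half-reduction with i-Bu2AlH (CH2Cl2, −78 °C) should give lactol 7.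

Step 6 (C-arylation). Attack along the equatorial (twist-boat) trajectory would give the 2,6-cis epimer. Loss of sulfinic acid could give the dihydropyran, or the sulfone may fail to ionise. The fallback sets out from 9 and comes back at 13, and replaces the cationic pathway by an anomeric anion. Reductive lithiation of 9 (lithium naphthalenide, THF, −78 °C) should give the configurationally stable axial organolithium {4-(benzyloxy)-6-{(1S)-1-(benzyloxy)-2-[4-(benzyloxy)phenyl]ethyl}oxan-2-yl}lithium F4, with lithium cis to the C4 benzyloxy group. Trapping with Bu3SnCl with retention should give the axial stannane tributyl{4-(benzyloxy)-6-{(1S)-1-(benzyloxy)-2-[4-(benzyloxy)phenyl]ethyl}oxan-2-yl}stannane F5. A stereoretentive Stille coupling of F5 with bromide 10 (Pd2(dba)3 as zerovalent palladium source, JackiePhos, CuCl, KF, 1,4-dioxane, 110 °C) should give 13.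

Step 5 (benzylation beside the anomeric sulfone). Thermal loss of benzenesulfinic acid could outrun etherification of the hindered axial alcohol. The fallback sets out from 8 and comes back at 14, and changes the protecting group and the end game. Silylation (TBSCl, imidazole, DMF, rt) should give (4R,6S)-2-(benzenesulfonyl)-6-{(1S)-1-(benzyloxy)-2-[4-(benzyloxy)phenyl]ethyl}-4-[(tert-butyldimethylsilyl)oxy]oxane F6. Coupling with diarylzinc 12 as in step 6 should give (2S,4S,6S)-2-[4-(benzyloxy)-3-methoxyphenyl]-6-{(1S)-1-(benzyloxy)-2-[4-(benzyloxy)phenyl]ethyl}-4-[(tert-butyldimethylsilyl)oxy]oxane F7. Desilylation (Bu4NF, THF, rt) should give (2S,4S,6S)-2-[4-(benzyloxy)-3-methoxyphenyl]-6-{(1S)-1-(benzyloxy)-2-[4-(benzyloxy)phenyl]ethyl}oxan-4-ol F8, and hydrogenolysis as in step 7 should give 14.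

Further compounds
F1 | step 3 | methyl (5S,6S)-6-(benzyloxy)-7-[4-(benzyloxy)phenyl]-5-hydroxy-3-oxoheptanoate | COC(=O)CC(=O)C[C@H](O)[C@@H](OCc1ccccc1)Cc1ccc(OCc2ccccc2)cc1
F2 | step 3 | methyl (3R,5S,6S)-6-(benzyloxy)-7-[4-(benzyloxy)phenyl]-3,5-dihydroxyheptanoate | COC(=O)C[C@H](O)C[C@H](O)[C@@H](OCc1ccccc1)Cc1ccc(OCc2ccccc2)cc1
F3 | step 3 | (4R,6S)-6-{(1S)-1-(benzyloxy)-2-[4-(benzyloxy)phenyl]ethyl}-4-hydroxyoxan-2-one | O=C1C[C@H](O)C[C@@H]([C@@H](OCc2ccccc2)Cc2ccc(OCc3ccccc3)cc2)O1
F4 | step 6 | {4-(benzyloxy)-6-{(1S)-1-(benzyloxy)-2-[4-(benzyloxy)phenyl]ethyl}oxan-2-yl}lithium (axial, Li cis to the C4 benzyloxy group) | [Li][C@@H]1C[C@H](OCc2ccccc2)C[C@@H]([C@@H](OCc2ccccc2)Cc2ccc(OCc3ccccc3)cc2)O1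
F5 | step 6 | tributyl{4-(benzyloxy)-6-{(1S)-1-(benzyloxy)-2-[4-(benzyloxy)phenyl]ethyl}oxan-2-yl}stannane (axial, Sn cis to the C4 benzyloxy group) | CCCC[Sn](CCCC)(CCCC)[C@@H]1C[C@H](OCc2ccccc2)C[C@@H]([C@@H](OCc2ccccc2)Cc2ccc(OCc3ccccc3)cc2)O1
F6 | step 5 | (4R,6S)-2-(benzenesulfonyl)-6-{(1S)-1-(benzyloxy)-2-[4-(benzyloxy)phenyl]ethyl}-4-[(tert-butyldimethylsilyl)oxy]oxane | O=S(=O)(c1ccccc1)C1C[C@H](O[Si](C)(C)C(C)(C)C)C[C@@H]([C@@H](OCc2ccccc2)Cc2ccc(OCc3ccccc3)cc2)O1
F7 | step 5 | (2S,4S,6S)-2-[4-(benzyloxy)-3-methoxyphenyl]-6-{(1S)-1-(benzyloxy)-2-[4-(benzyloxy)phenyl]ethyl}-4-[(tert-butyldimethylsilyl)oxy]oxane | COc1cc([C@@H]2C[C@H](O[Si](C)(C)C(C)(C)C)C[C@@H]([C@@H](OCc3ccccc3)Cc3ccc(OCc4ccccc4)cc3)O2)ccc1OCc1ccccc1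
F8 | step 5 | (2S,4S,6S)-2-[4-(benzyloxy)-3-methoxyphenyl]-6-{(1S)-1-(benzyloxy)-2-[4-(benzyloxy)phenyl]ethyl}oxan-4-ol | COc1cc([C@@H]2C[C@H](O)C[C@@H]([C@@H](OCc3ccccc3)Cc3ccc(OCc4ccccc4)cc3)O2)ccc1OCc1ccccc1
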